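**Strategy.** Ring C of the target, the pyran-4-one, bears oxygen on both carbons of its C2=C3 bond: the ring oxygen O1 on C2 and the sulfated oxygen on C3. Two adjacent oxygenated sp2 carbons of this kind are what an enone alkene becomes on oxidative ring closure, so the route cuts O1–C2 and C3–O together. One alkaline peroxide treatment of a fully benzylated 2'-hydroxychalcone closes ring C and installs the 3-hydroxyl, which is then the only free hydroxyl and the only site open to sulfation. The precursor, chalcone 8, carries benzyl ethers on every other oxygen and comes from a symmetric phenol by C-acetylation and aldol condensation. Sulfation and one hydrogenolysis complete the synthesis.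

Key step: step 4

Assumption: the target is drawn as the free hydrogen sulfate, so the sulfate is carried as its sodium salt and protonated only in the last operation; racemic, non-isolated intermediates are drawn as one enantiomer.

**Route**

Step 1
Reactants: 1 3,4,5-tris(benzyloxy)benzaldehyde
Product: 3 3,4,5-tris(benzyloxy)phenol, via 3,4,5-tris(benzyloxy)phenyl formate 2 (not isolated)
Conditions: mCPBA, CH2Cl2, 0 °C → rt; aq. Na2S2O3/NaHCO3 wash; then K2CO3 (cat.), MeOH, rt
Reagents that add atoms: mCPBA (3-chloroperoxybenzoic acid), O=C(OO)c1cccc(Cl)c1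
Why: Baeyer–Villiger oxidation with a peracid (the Dakin-type route for an aldehyde that has no free ortho or para hydroxyl) should give formate 2, because the para-benzyloxy group makes the aryl ring migrate in preference to hydride, and mild methanolysis then frees the phenol without touching the benzyl ethers.

Step 2
Reactants: 3 3,4,5-tris(benzyloxy)phenol
Product: 6 1-[2,3,4-tris(benzyloxy)-6-hydroxyphenyl]ethan-1-one, via 3,4,5-tris(benzyloxy)phenyl acetate 4 (not isolated), via 2-acetyl-3,4,5-tris(benzyloxy)phenyl acetate 5 (not isolated)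
Conditions: AcOH, TFAA, CH2Cl2, 0 °C → rt; aq. NaHCO3 work-up; then K2CO3, MeOH/THF, rt
Reagents that add atoms: acetic acid, CC(=O)O
Why: Friedel–Crafts acylation by the mixed anhydride acetyl trifluoroacetate needs no metal Lewis acid, so the benzyl ethers that an AlCl3 or BF3 Fries rearrangement would strip should survive; the phenol is O-acetylated first, the ring is then C-acylated at one of the two symmetry-equivalent free positions (ortho and para to benzyloxy groups), and methanolysis of the aryl acetate frees the chelated phenol as a single regioisomer.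

Step 3
Reactants: 6 1-[2,3,4-tris(benzyloxy)-6-hydroxyphenyl]ethan-1-one; 7 4-(benzyloxy)benzaldehyde
Product: 8 (E)-3-[4-(benzyloxy)phenyl]-1-[2,3,4-tris(benzyloxy)-6-hydroxyphenyl]prop-2-en-1-one
Conditions: KOH (50% aq.), EtOH/THF, rt
Reagents that add atoms: none
Why: Claisen–Schmidt (crossed aldol) condensation, in which the enolate of methyl ketone 6 adds to the non-enolisable aldehyde 7 and E1cB loss of water gives the conjugated enone in its thermodynamically preferred E geometry, while the benzyl ethers and the chelated hydroxyl are inert to KOH.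

Step 4
Reactants: 8 (E)-3-[4-(benzyloxy)phenyl]-1-[2,3,4-tris(benzyloxy)-6-hydroxyphenyl]prop-2-en-1-one
Product: 10 5,6,7-tris(benzyloxy)-2-[4-(benzyloxy)phenyl]-3-hydroxy-4H-chromen-4-one, via trans-dihydroflavonol 9 (not isolated)
Conditions: 30% aq. H2O2 (excess), 2 M aq. NaOH, MeOH/THF, 0 °C → rt
Reagents that add atoms: hydrogen peroxide, OO
Why: Hydroxide turns the free hydroxyl into its phenoxide, which adds to the enone β-carbon (oxa-Michael addition) to give a flavanone enolate; the enolate attacks hydrogen peroxide at oxygen through C3 to give trans-dihydroflavonol 9, and the same alkaline peroxide medium dehydrogenates 9 across C2–C3 to flavonol 10. The closest known reaction is the Algar–Flynn–Oyamada oxidation of 2'-hydroxychalcones, which is also used on members that carry an alkoxy group flanking the carbonyl. Ring C is closed in the 6-endo-trig mode by oxygen on carbon. The two stereocentres of 9 (C2 and C3, trans) are erased by the dehydrogenation, so the product has none. The selectivity needed is closure at the β-carbon and not at the α-carbon of a competing chalcone epoxide (5-exo, the aurone pathway), which the benzyloxy group next to the carbonyl encourages by twisting the enone out of the plane of ring A. It is counted on to come from the para-benzyloxy donor on ring B, which stabilises positive character at the benzylic β-carbon and so steers either intermediate towards six-ring closure, supported by low temperature and excess base to keep cyclisation ahead of epoxidation.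

Step 5
Reactants: 10 5,6,7-tris(benzyloxy)-2-[4-(benzyloxy)phenyl]-3-hydroxy-4H-chromen-4-one
Product: 12 sodium 5,6,7-tris(benzyloxy)-2-[4-(benzyloxy)phenyl]-4-oxo-4H-chromen-3-yl sulfate, via pyridinium sulfate salt 11 (not isolated)
Conditions: SO3·pyridine, pyridine, 50 °C; then 1 M aq. NaOH to pH 8, 0 °C
Reagents that add atoms: sulfur trioxide–pyridine complex, O=S(=O)([O-])[n+]1ccccc1; sodium hydroxide, [Na+].[OH-]
Why: O-sulfonation of an acidic enolic hydroxyl with an SO3–amine complex is standard sulfation chemistry and can only occur at the 3-hydroxyl, the one free OH of 10, and exchange to the sodium salt removes pyridine, which would otherwise inhibit the benzyl ether hydrogenolysis that follows.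

Step 6
Reactants: 12 sodium 5,6,7-tris(benzyloxy)-2-[4-(benzyloxy)phenyl]-4-oxo-4H-chromen-3-yl sulfate
Product: 14 5,6,7-trihydroxy-2-(4-hydroxyphenyl)-4-oxo-4H-chromen-3-yl hydrogen sulfate (the target), via debenzylated sodium sulfate 13 (not isolated)
Conditions: H2 (1 atm), 10% Pd/C, THF/MeOH, rt; filtration under argon; then HCl (1.0 equiv, 0.1 M aq.), 0 °C, immediate C18 desalting and freeze-drying
Reagents that add atoms: none
Why: Hydrogenolysis of benzyl aryl ethers over Pd/C is neutral and should leave the sulfate monoester salt and the chromone C2=C3 bond intact, and one cold equivalent of acid then converts the salt into the hydrogen sulfate without the prolonged acidity that would hydrolyse it.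

**Compound list**

1 | 3,4,5-tris(benzyloxy)benzaldehyde | O=Cc1cc(OCc2ccccc2)c(OCc2ccccc2)c(OCc2ccccc2)c1 | starting material
2 | 3,4,5-tris(benzyloxy)phenyl formate (not isolated) | O=COc1cc(OCc2ccccc2)c(OCc2ccccc2)c(OCc2ccccc2)c1 | intermediate
3 | 3,4,5-tris(benzyloxy)phenol | Oc1cc(OCc2ccccc2)c(OCc2ccccc2)c(OCc2ccccc2)c1 | intermediate
4 | 3,4,5-tris(benzyloxy)phenyl acetate (not isolated) | CC(=O)Oc1cc(OCc2ccccc2)c(OCc2ccccc2)c(OCc2ccccc2)c1 | intermediate
5 | 2-acetyl-3,4,5-tris(benzyloxy)phenyl acetate (not isolated) | CC(=O)Oc1cc(OCc2ccccc2)c(OCc2ccccc2)c(OCc2ccccc2)c1C(C)=O | intermediate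
6 | 1-[2,3,4-tris(benzyloxy)-6-hydroxyphenyl]ethan-1-one | CC(=O)c1c(O)cc(OCc2ccccc2)c(OCc2ccccc2)c1OCc1ccccc1 | intermediate
7 | 4-(benzyloxy)benzaldehyde | O=Cc1ccc(OCc2ccccc2)cc1 | starting material
8 | (E)-3-[4-(benzyloxy)phenyl]-1-[2,3,4-tris(benzyloxy)-6-hydroxyphenyl]prop-2-en-1-one | O=C(/C=C/c1ccc(OCc2ccccc2)cc1)c1c(O)cc(OCc2ccccc2)c(OCc2ccccc2)c1OCc1ccccc1 | intermediate
9 | rac-(2R,3R)-5,6,7-tris(benzyloxy)-2-[4-(benzyloxy)phenyl]-3-hydroxy-2,3-dihydro-4H-chromen-4-one (trans; not isolated) | O[C@@H]1[C@@H](c2ccc(OCc3ccccc3)cc2)Oc2cc(OCc3ccccc3)c(OCc3ccccc3)c(OCc3ccccc3)c2C1=O | intermediate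
10 | 5,6,7-tris(benzyloxy)-2-[4-(benzyloxy)phenyl]-3-hydroxy-4H-chromen-4-one | O=c1c(O)c(-c2ccc(OCc3ccccc3)cc2)oc2cc(OCc3ccccc3)c(OCc3ccccc3)c(OCc3ccccc3)c12 | intermediate
11 | pyridinium 5,6,7-tris(benzyloxy)-2-[4-(benzyloxy)phenyl]-4-oxo-4H-chromen-3-yl sulfate (not isolated) | O=c1c(OS(=O)(=O)[O-])c(-c2ccc(OCc3ccccc3)cc2)oc2cc(OCc3ccccc3)c(OCc3ccccc3)c(OCc3ccccc3)c12.c1cc[nH+]cc1 | intermediate
12 | sodium 5,6,7-tris(benzyloxy)-2-[4-(benzyloxy)phenyl]-4-oxo-4H-chromen-3-yl sulfate | O=c1c(OS(=O)(=O)[O-])c(-c2ccc(OCc3ccccc3)cc2)oc2cc(OCc3ccccc3)c(OCc3ccccc3)c(OCc3ccccc3)c12.[Na+] | intermediate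
13 | sodium 5,6,7-trihydroxy-2-(4-hydroxyphenyl)-4-oxo-4H-chromen-3-yl sulfate (not isolated) | O=c1c(OS(=O)(=O)[O-])c(-c2ccc(O)cc2)oc2cc(O)c(O)c(O)c12.[Na+] | intermediate
14 | 5,6,7-trihydroxy-2-(4-hydroxyphenyl)-4-oxo-4H-chromen-3-yl hydrogen sulfate | O=c1c(OS(=O)(=O)O)c(-c2ccc(O)cc2)oc2cc(O)c(O)c(O)c12 | target

**Totals**

Total step count: 6. Longest linear sequence: 6 steps (1 to 14; aldehyde 7 is a purchased building block).

**Steps most likely to fail**

Step 4. The phenoxide may close onto the α-carbon of a transient chalcone epoxide (5-exo) instead of the β-carbon. The benzyloxy group beside the carbonyl twists the enone and slows the 6-endo conjugate addition, so material would drain into the five-ring benzofuranone manifold. The fallback sets out from chalcone 8 and returns at flavonol 10. Chalcone 8 would be cyclised and dehydrogenated with catalytic I2 in DMSO at about 110 °C to the flavone 5,6,7-tris(benzyloxy)-2-[4-(benzyloxy)phenyl]-4H-chromen-4-one F1, in which ring C is already closed, so no five-ring closure is possible afterwards. Epoxidation of the C2=C3 enol ether bond with DMDO in acetone/CH2Cl2 at 0 °C would give the racemic cis-fused epoxide 5,6,7-tris(benzyloxy)-2-[4-(benzyloxy)phenyl]-2,3-epoxy-2,3-dihydro-4H-chromen-4-one F2. Catalytic p-TsOH would open it at C2 and, after loss of the C3 proton, deliver 10.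

Step 2. The trifluoroacetic acid released may cleave or transfer a benzyl group, most easily the one that ends up next to the new carbonyl, or the sequence may stall at the O-acetate stage without C-acylation. The fallback sets out from phenol 3 and returns at ketone 6, and avoids electrophilic acylation altogether. Mono-iodination of 3 with one equivalent of NIS in MeCN at 0 °C (the two open positions are equivalent) would give 3,4,5-tris(benzyloxy)-2-iodophenol F3. Stille coupling with tributyl(1-ethoxyvinyl)stannane, Pd(PPh3)4 (zerovalent palladium) and CuI in DMF at 80 °C would give the enol ether 3,4,5-tris(benzyloxy)-2-(1-ethoxyethenyl)phenol F4. Brief hydrolysis with dilute aqueous HCl in THF at rt would unmask the methyl ketone 6.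

Step 6. The hydrogenolysis may stall part-way through catalyst inhibition by traces of pyridine or sulfur species, the sulfate may be lost by solvolysis during reduction or acidification, and the liberated trihydroxylated ring A may oxidise in air. The fallback sets out from flavonol 10 and returns at target 14, with the order of events reversed so that no sulfate is present during the reduction. Hydrogenolysis of 10 (H2, Pd/C, THF/MeOH) would give 3,5,6,7-tetrahydroxy-2-(4-hydroxyphenyl)-4H-chromen-4-one F5. Mono-sulfation with tetrabutylammonium hydrogen sulfate and DCC in pyridine in the cold, conditions known to esterify the 3-hydroxyl of flavonols first, would give tetrabutylammonium 5,6,7-trihydroxy-2-(4-hydroxyphenyl)-4-oxo-4H-chromen-3-yl sulfate F6. The extra 6-hydroxyl, hindered between two oxygens, is expected to react late. One cold equivalent of HCl and C18 desalting would give 14.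

**Further compounds**

F1 | step 4 | 5,6,7-tris(benzyloxy)-2-[4-(benzyloxy)phenyl]-4H-chromen-4-one | O=c1cc(-c2ccc(OCc3ccccc3)cc2)oc2cc(OCc3ccccc3)c(OCc3ccccc3)c(OCc3ccccc3)c12
F2 | step 4 | 5,6,7-tris(benzyloxy)-2-[4-(benzyloxy)phenyl]-2,3-epoxy-2,3-dihydro-4H-chromen-4-one (racemic, cis-fused; one enantiomer drawn) | O=C1c2c(OCc3ccccc3)c(OCc3ccccc3)c(OCc3ccccc3)cc2O[C@]2(c3ccc(OCc4ccccc4)cc3)O[C@H]12
F3 | step 2 | 3,4,5-tris(benzyloxy)-2-iodophenol | Oc1cc(OCc2ccccc2)c(OCc2ccccc2)c(OCc2ccccc2)c1I
F4 | step 2 | 3,4,5-tris(benzyloxy)-2-(1-ethoxyethenyl)phenol | C=C(OCC)c1c(O)cc(OCc2ccccc2)c(OCc2ccccc2)c1OCc1ccccc1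
F5 | step 6 | 3,5,6,7-tetrahydroxy-2-(4-hydroxyphenyl)-4H-chromen-4-one | O=c1c(O)c(-c2ccc(O)cc2)oc2cc(O)c(O)c(O)c12
F6 | step 6 | tetrabutylammonium 5,6,7-trihydroxy-2-(4-hydroxyphenyl)-4-oxo-4H-chromen-3-yl sulfate | O=c1c(OS(=O)(=O)[O-])c(-c2ccc(O)cc2)oc2cc(O)c(O)c(O)c12.CCCC[N+](CCCC)(CCCC)CCCC
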